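**Plan**

1. Numbering used throughout: C1 (methyl-bearing fusion carbon), C2, C3, C4 (isopropyl carbinol), C5 (fusion CH), C6 (aroyloxy), C7=C8 (methyl on C8), C9 (acetoxy), C10; α is the face of the C1 methyl group, β the face of H-5 (trans fusion).
2. Retrosynthetic cuts, in order: the two ester C–O bonds; the C9–O and C8–CH3 bonds (back to a C6 ketone with a bare C7–C10 chain); the C4–isopropyl bond (back to a C4 ketone); C2=C3 by ring-closing metathesis; finally C4–C5 (aldol to acrolein) and C1–vinyl (conjugate addition) on a cycloheptenone.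
3. Enabling feature: in the five-membered ring (C1–C5) the only unfunctionalised carbons, C2 and C3, are adjacent and sit between quaternary C1 and oxygen-bearing C4, so a C2=C3 alkene conjugated to a C4 ketone can be closed by metathesis on the intact seven-membered ring (C1, C5–C10) and leaves no trace after hydrogenation and isopropyl addition.
4. Forward order: the seven-membered ring is bought as 3-methylcycloheptenone and receives its C1 and C5 substituents (steps 1–6); the cyclopentenone is annulated (step 7); C4 and the C6–C9 segment are then elaborated and the esters attached (steps 8–18).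
5. Stereochemistry: C1 from the chiral copper catalyst; C5 from aldol attack anti to the bulky 1-silylvinyl group on C1; C4 from nucleophile attack anti to the angular methyl; C9 from peracid attack anti to the angular methyl; C6 from hydride delivery directed by the C4 hydroxyl.

Key step: step 7

Remark: the carbinol at C4 (steps 2–3) and the oxygen-bearing C6 centre (steps 3–10) are temporary stereocentres drawn as the isomers expected from the stated controls; they are erased in steps 4 and 11, and C6 is set for good in step 16.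
Remark: 4-(tert-butyldimethylsilyloxy)benzoic acid is taken as a purchasable building block.
Remark: bicyclic intermediates are named on the perhydroazulene (bicyclo[5.3.0]decane) skeleton with the numbering of line 1; 1α-methyl with 5βH means trans ring fusion.

**Route**

Step 1
Reactants: 1 3-methylcyclohept-2-en-1-one; 2 ethynyltrimethylsilane
Product: 5 (R)-3-methyl-1-(trimethylsilyloxy)-3-[1-(trimethylsilyl)ethenyl]cyclohept-1-ene, via vinylalane 3 (not isolated), via aluminium enolate 4 (not isolated)
Conditions: 2, iBu2AlH, hexanes/THF, 55 °C; then 1, Cu(OTf)2 (5 mol%), chiral sulfonate-bearing imidazolinium salt (N-heterocyclic carbene precursor, 5 mol%), THF, −78 → 4 °C; then Me3SiOTf, −78 → 0 °C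
Reagents that add atoms: trimethylsilyl trifluoromethanesulfonate C[Si](C)(C)OS(=O)(=O)C(F)(F)F
Why: Hydroalumination of the silylalkyne gives the α-silyl vinylalane, which undergoes copper-catalysed enantioselective conjugate addition to the β-methyl enone so that the chiral carbene ligand sets the quaternary C1 centre (R, alkenyl group β), and the regiodefined aluminium enolate is captured on oxygen as the C5=C6 enol silane.

Step 2
Reactants: 5 (R)-3-methyl-1-(trimethylsilyloxy)-3-[1-(trimethylsilyl)ethenyl]cyclohept-1-ene; 6 acrolein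
Product: 8 2-(1-hydroxyprop-2-en-1-yl)-3-methyl-3-[1-(trimethylsilyl)ethenyl]cycloheptan-1-one (anti aldol; side chain trans to the silylvinyl group), via lithium enolate 7 (not isolated)
Conditions: MeLi, THF, 0 °C; then 6, −78 °C
Reagents that add atoms: none
Why: Methyllithium cleaves the O–Si bond to the regiospecific lithium enolate, which undergoes 1,2-aldol addition to acrolein on the C5 face opposite the bulky 1-(trimethylsilyl)vinyl group so that the new C4–C5 bond is α, while the closed Zimmerman–Traxler transition state of the ring-fixed E-enolate should give the anti carbinol at C4.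

Step 3
Reactants: 8 2-(1-hydroxyprop-2-en-1-yl)-3-methyl-3-[1-(trimethylsilyl)ethenyl]cycloheptan-1-one
Product: 9 2-(1-hydroxyprop-2-en-1-yl)-3-methyl-3-[1-(trimethylsilyl)ethenyl]cycloheptan-1-ol (1,3-syn diol; ring hydroxyl β, trans to the side chain)
Conditions: Et2BOMe, NaBH4, THF/MeOH (4:1), −78 °C; MeOH co-evaporation
Reagents that add atoms: none
Why: In this Narasaka–Prasad reduction the boron chelate of the β-hydroxy ketone takes external hydride to give the 1,3-syn diol, which for the anti aldol places the C6 hydroxyl on the β face, trans to the C5 side chain.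

Step 4
Reactants: 9 2-(1-hydroxyprop-2-en-1-yl)-3-methyl-3-[1-(trimethylsilyl)ethenyl]cycloheptan-1-ol
Product: 10 1-{2-hydroxy-7-methyl-7-[1-(trimethylsilyl)ethenyl]cycloheptyl}prop-2-en-1-one (acyl α; hydroxyl and silylvinyl β)
Conditions: MnO2 (activated, excess), CH2Cl2, rt
Reagents that add atoms: none
Why: Activated MnO2 oxidises only the allylic vinyl carbinol at C4 to the vinyl ketone and leaves the saturated C6 carbinol, which also removes the temporary C4 stereocentre.

Step 5
Reactants: 10 1-{2-hydroxy-7-methyl-7-[1-(trimethylsilyl)ethenyl]cycloheptyl}prop-2-en-1-one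
Product: 11 1-{2-methyl-2-[1-(trimethylsilyl)ethenyl]-7-(triisopropylsilyloxy)cycloheptyl}prop-2-en-1-one (same relative configuration)
Conditions: iPr3SiOTf, 2,6-lutidine, CH2Cl2, −78 → 0 °C
Reagents that add atoms: triisopropylsilyl trifluoromethanesulfonate CC(C)[Si](OS(=O)(=O)C(F)(F)F)(C(C)C)C(C)C
Why: Silyl triflate silylation of the hindered secondary alcohol blocks oxa-Michael closure onto the enone and installs an ether that is stable to the acid of the next step.

Step 6
Reactants: 11 1-{2-methyl-2-[1-(trimethylsilyl)ethenyl]-7-(triisopropylsilyloxy)cycloheptyl}prop-2-en-1-one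
Product: 12 1-[(1S,2S,7S)-2-ethenyl-2-methyl-7-(triisopropylsilyloxy)cycloheptyl]prop-2-en-1-one (vinyl β, acryloyl α, silyloxy β)
Conditions: CF3CO2H, CH2Cl2, 0 °C → rt
Reagents that add atoms: none
Why: In this protodesilylation of the vinylsilane, ipso protonation gives a β-silyl-stabilised cation that loses the silyl group to trifluoroacetate, which unveils the C1 vinyl group while the triisopropylsilyl ether and the enone should persist.

Step 7
Reactants: 12 1-[(1S,2S,7S)-2-ethenyl-2-methyl-7-(triisopropylsilyloxy)cycloheptyl]prop-2-en-1-one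
Product: 13 (3aS,8S,8aS)-3a-methyl-8-(triisopropylsilyloxy)-3a,4,5,6,7,8-hexahydroazulen-1(8aH)-one (trans-fused; skeletal C2=C3, C4 ketone, 6β-silyloxy)
Conditions: second-generation Grubbs catalyst RuCl2(=CHPh)(PCy3)(H2IMes) (5 mol%), CH2Cl2 (0.005 M), 40 °C
Reagents that add atoms: none
Why: The ruthenium benzylidene exchanges onto the electron-rich C1 vinyl group, the resulting alkylidene adds [2+2] to the neighbouring acryloyl alkene, and cycloreversion of the ruthenacyclobutane forms C2=C3 with loss of ethene. The closest known reaction type is ring-closing enone–olefin metathesis to cyclopent-2-enones with N-heterocyclic-carbene ruthenium catalysts. The single ring formed is the five-membered C1–C5 ring, closed by intramolecular metathesis of two terminal alkenes so that C2=C3 becomes endocyclic and conjugated to the C4 ketone. No stereocentre is created, and the trans ring fusion follows from the trans arrangement of vinyl and acryloyl groups already fixed at C1 and C5. The step needs ring closure to outrun intermolecular cross-metathesis of the acryloyl group and needs C5 to keep its configuration, which high dilution, the proximity of the two alkenes on adjacent ring carbons (helped by the quaternary C1) and the neutral, base-free medium should secure.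

Step 8
Reactants: 13 (3aS,8S,8aS)-3a-methyl-8-(triisopropylsilyloxy)-3a,4,5,6,7,8-hexahydroazulen-1(8aH)-one
Product: 14 1α-methyl-6β-(triisopropylsilyloxy)-5βH-perhydroazulen-4-one
Conditions: H2 (1 atm), 10% Pd/C, EtOAc, rt
Reagents that add atoms: none
Why: Heterogeneous catalytic hydrogenation saturates the only alkene, the enone C2=C3 bond, and leaves the ketone and the silyl ether untouched.

Step 9
Reactants: 14 1α-methyl-6β-(triisopropylsilyloxy)-5βH-perhydroazulen-4-one
Product: 15 4β-isopropyl-1α-methyl-6β-(triisopropylsilyloxy)-5βH-perhydroazulen-4α-ol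
Conditions: iPrMgCl, CeCl3 (anhydrous), THF, −78 → 0 °C
Reagents that add atoms: isopropylmagnesium chloride CC(C)[Mg]Cl
Why: This CeCl3-promoted Grignard 1,2-addition, which suppresses enolisation and β-hydride reduction, should deliver the isopropyl group to the C4 ketone from the β face, anti to the angular C1 methyl that shields the α face of the trans-fused cyclopentanone, giving the tertiary alcohol with the hydroxyl α (cis to the methyl).

Step 10
Reactants: 15 4β-isopropyl-1α-methyl-6β-(triisopropylsilyloxy)-5βH-perhydroazulen-4α-ol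
Product: 16 4β-isopropyl-1α-methyl-5βH-perhydroazulene-4α,6β-diol
Conditions: Bu4NF, THF, rt → 40 °C
Reagents that add atoms: none
Why: Fluoride-mediated cleavage of the silyl ether frees the C6 hydroxyl without affecting the tertiary alcohol.

Step 11
Reactants: 16 4β-isopropyl-1α-methyl-5βH-perhydroazulene-4α,6β-diol
Product: 17 4α-hydroxy-4β-isopropyl-1α-methyl-5βH-perhydroazulen-6-one
Conditions: Dess–Martin periodinane, pyridine, CH2Cl2, 0 °C → rt
Reagents that add atoms: none
Why: Dess–Martin oxidation converts the secondary C6 alcohol into the ketone, erasing the temporary C6 centre, and cannot touch the tertiary C4 alcohol.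

Step 12
Reactants: 17 4α-hydroxy-4β-isopropyl-1α-methyl-5βH-perhydroazulen-6-one
Product: 19 4β-isopropyl-1α-methyl-4α-(trimethylsilyloxy)-5βH-hydroazul-7-en-6-one, via bis-silyl enol ether 18 (not isolated)
Conditions: Me3SiCl, LiN(iPr)2, THF, −78 °C; then Pd(OAc)2, MeCN, rt
Reagents that add atoms: chlorotrimethylsilane C[Si](C)(C)Cl
Why: Kinetic deprotonation with in situ silylation caps the tertiary alcohol and forms the less substituted C6=C7 enol silane (C5 is a shielded methine), and Saegusa–Ito oxidation with Pd(OAc)2 then gives the C7=C8 enone.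

Step 13
Reactants: 19 4β-isopropyl-1α-methyl-4α-(trimethylsilyloxy)-5βH-hydroazul-7-en-6-one
Product: 21 4β-isopropyl-1α,8-dimethyl-4α-(trimethylsilyloxy)-5βH-hydroazul-7-en-6-one, via enol silane 20 (not isolated)
Conditions: Me2CuLi (from CuI, MeLi), Me3SiCl, THF, −78 °C; then Pd(OAc)2, MeCN, rt
Reagents that add atoms: lithium dimethylcuprate [Li+].C[Cu-]C
Why: Cuprate conjugate addition with chlorosilane trapping places the methyl group on C8 (its configuration is irrelevant), and a second Saegusa–Ito oxidation of the resulting enol silane restores the C7=C8 double bond, now carrying the methyl group.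

Step 14
Reactants: 21 4β-isopropyl-1α,8-dimethyl-4α-(trimethylsilyloxy)-5βH-hydroazul-7-en-6-one
Product: 24 4α,9β-dihydroxy-4β-isopropyl-1α,8-dimethyl-5βH-hydroazul-7-en-6-one, via dienol silyl ether 22 (not isolated), via silyloxy enone 23 (not isolated)
Conditions: Me3SiOTf, Et3N, CH2Cl2, 0 °C → rt; then mCPBA, CH2Cl2, −20 °C; then citric acid (10 mol%), MeOH, rt
Reagents that add atoms: 3-chloroperoxybenzoic acid OOC(=O)c1cccc(Cl)c1
Why: In this vinylogous Rubottom oxidation, soft enolisation gives the linear C6-silyloxy 6,8-dienol ether (the α′ position C5 is a blocked methine), the peracid should epoxidise the electron-rich distal C8=C9 bond from the β face, anti to the axial C1 methyl, collapse returns the enone with a 9β-silyloxy group, and mild methanolysis removes both trimethylsilyl groups.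

Step 15
Reactants: 24 4α,9β-dihydroxy-4β-isopropyl-1α,8-dimethyl-5βH-hydroazul-7-en-6-one
Product: 25 9β-acetoxy-4α-hydroxy-4β-isopropyl-1α,8-dimethyl-5βH-hydroazul-7-en-6-one
Conditions: Ac2O, pyridine, DMAP (5 mol%), CH2Cl2, 0 °C
Reagents that add atoms: acetic anhydride CC(=O)OC(C)=O
Why: Acylation with acetic anhydride takes the secondary allylic C9 alcohol and leaves the hindered tertiary C4 alcohol.

Step 16
Reactants: 25 9β-acetoxy-4α-hydroxy-4β-isopropyl-1α,8-dimethyl-5βH-hydroazul-7-en-6-one
Product: 26 9β-acetoxy-4β-isopropyl-1α,8-dimethyl-5βH-hydroazul-7-ene-4α,6β-diol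
Conditions: Me4NBH(OAc)3, MeCN/AcOH (1:1), −30 → 0 °C
Reagents that add atoms: none
Why: In this Evans–Saksena reduction the C4 hydroxyl exchanges onto boron and delivers hydride intramolecularly to the α face of the C6 carbonyl (1,2-reduction of the enone), which should give the 1,3-anti diol, that is the 6β-alcohol.

Step 17
Reactants: 26 9β-acetoxy-4β-isopropyl-1α,8-dimethyl-5βH-hydroazul-7-ene-4α,6β-diol; 27 4-(tert-butyldimethylsilyloxy)benzoic acid
Product: 28 9β-acetoxy-4α-hydroxy-4β-isopropyl-1α,8-dimethyl-5βH-hydroazul-7-en-6β-yl 4-(tert-butyldimethylsilyloxy)benzoate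
Conditions: DCC, DMAP (10 mol%), CH2Cl2, rt
Reagents that add atoms: none
Why: Steglich esterification acylates the secondary allylic C6 alcohol with the silyl-protected acid, the tertiary C4 alcohol being unreactive.

Step 18
Reactants: 28 9β-acetoxy-4α-hydroxy-4β-isopropyl-1α,8-dimethyl-5βH-hydroazul-7-en-6β-yl 4-(tert-butyldimethylsilyloxy)benzoate
Product: 29 (3R,3aS,4S,7S,8aR)-7-acetoxy-3-hydroxy-6,8a-dimethyl-3-(propan-2-yl)-1,2,3,3a,4,7,8,8a-octahydroazulen-4-yl 4-hydroxybenzoate (CNP0305796.2)
Conditions: Bu4NF, AcOH, THF, 0 °C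
Reagents that add atoms: none
Why: Buffered fluoride cleaves the aryl silyl ether far faster than it affects the two esters, releasing the phenol of the target.

**Compound list**

1 | 3-methylcyclohept-2-en-1-one | CC1=CC(=O)CCCC1 | starting material
2 | ethynyltrimethylsilane | C#C[Si](C)(C)C | starting material
3 | diisobutyl[1-(trimethylsilyl)ethenyl]aluminium | C=C([Si](C)(C)C)[Al](CC(C)C)CC(C)C | intermediate
4 | diisobutylaluminium (R)-3-methyl-3-[1-(trimethylsilyl)ethenyl]cyclohept-1-en-1-olate | C=C([Si](C)(C)C)[C@]1(C)CCCCC(O[Al](CC(C)C)CC(C)C)=C1 | intermediate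
5 | (R)-3-methyl-1-(trimethylsilyloxy)-3-[1-(trimethylsilyl)ethenyl]cyclohept-1-ene | C=C([Si](C)(C)C)[C@]1(C)CCCCC(O[Si](C)(C)C)=C1 | intermediate
6 | acrolein (prop-2-enal) | C=CC=O | starting material
7 | lithium (R)-3-methyl-3-[1-(trimethylsilyl)ethenyl]cyclohept-1-en-1-olate | C=C([Si](C)(C)C)[C@]1(C)CCCCC([O-])=C1.[Li+] | intermediate
8 | 2-(1-hydroxyprop-2-en-1-yl)-3-methyl-3-[1-(trimethylsilyl)ethenyl]cycloheptan-1-one (anti aldol; side chain trans to the silylvinyl group) | C=C([Si](C)(C)C)[C@]1(C)CCCCC(=O)[C@H]1[C@H](O)C=C | intermediate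
9 | 2-(1-hydroxyprop-2-en-1-yl)-3-methyl-3-[1-(trimethylsilyl)ethenyl]cycloheptan-1-ol (1,3-syn diol; ring hydroxyl trans to the side chain) | C=C([Si](C)(C)C)[C@]1(C)CCCC[C@H](O)[C@H]1[C@H](O)C=C | intermediate
10 | 1-{2-hydroxy-7-methyl-7-[1-(trimethylsilyl)ethenyl]cycloheptyl}prop-2-en-1-one (acyl α; hydroxyl and silylvinyl β) | C=C([Si](C)(C)C)[C@]1(C)CCCC[C@H](O)[C@H]1C(=O)C=C | intermediate
11 | 1-{2-methyl-2-[1-(trimethylsilyl)ethenyl]-7-(triisopropylsilyloxy)cycloheptyl}prop-2-en-1-one (acyl α; silyloxy and silylvinyl β) | C=C([Si](C)(C)C)[C@]1(C)CCCC[C@H](O[Si](C(C)C)(C(C)C)C(C)C)[C@H]1C(=O)C=C | intermediate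
12 | 1-[(1S,2S,7S)-2-ethenyl-2-methyl-7-(triisopropylsilyloxy)cycloheptyl]prop-2-en-1-one | C=C[C@]1(C)CCCC[C@H](O[Si](C(C)C)(C(C)C)C(C)C)[C@H]1C(=O)C=C | intermediate
13 | (3aS,8S,8aS)-3a-methyl-8-(triisopropylsilyloxy)-3a,4,5,6,7,8-hexahydroazulen-1(8aH)-one | O=C1C=C[C@]2(C)CCCC[C@H](O[Si](C(C)C)(C(C)C)C(C)C)[C@@H]12 | intermediate
14 | 1α-methyl-6β-(triisopropylsilyloxy)-5βH-perhydroazulen-4-one | O=C1CC[C@]2(C)CCCC[C@H](O[Si](C(C)C)(C(C)C)C(C)C)[C@@H]12 | intermediate
15 | 4β-isopropyl-1α-methyl-6β-(triisopropylsilyloxy)-5βH-perhydroazulen-4α-ol | CC(C)[C@]1(O)CC[C@]2(C)CCCC[C@H](O[Si](C(C)C)(C(C)C)C(C)C)[C@@H]12 | intermediate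
16 | 4β-isopropyl-1α-methyl-5βH-perhydroazulene-4α,6β-diol | CC(C)[C@]1(O)CC[C@]2(C)CCCC[C@H](O)[C@@H]12 | intermediate
17 | 4α-hydroxy-4β-isopropyl-1α-methyl-5βH-perhydroazulen-6-one | CC(C)[C@]1(O)CC[C@]2(C)CCCCC(=O)[C@@H]12 | intermediate
18 | 4β-isopropyl-1α-methyl-4α,6-bis(trimethylsilyloxy)-5βH-hydroazul-6-ene | CC(C)[C@]1(O[Si](C)(C)C)CC[C@]2(C)CCCC=C(O[Si](C)(C)C)[C@@H]12 | intermediate
19 | 4β-isopropyl-1α-methyl-4α-(trimethylsilyloxy)-5βH-hydroazul-7-en-6-one | CC(C)[C@]1(O[Si](C)(C)C)CC[C@]2(C)CCC=CC(=O)[C@@H]12 | intermediate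
20 | 4β-isopropyl-1α,8β-dimethyl-4α,6-bis(trimethylsilyloxy)-5βH-hydroazul-6-ene (C8 drawn as the expected epimer) | CC(C)[C@]1(O[Si](C)(C)C)CC[C@]2(C)CC[C@H](C)C=C(O[Si](C)(C)C)[C@@H]12 | intermediate
21 | 4β-isopropyl-1α,8-dimethyl-4α-(trimethylsilyloxy)-5βH-hydroazul-7-en-6-one | CC(C)[C@]1(O[Si](C)(C)C)CC[C@]2(C)CCC(C)=CC(=O)[C@@H]12 | intermediate
22 | 4β-isopropyl-1α,8-dimethyl-4α,6-bis(trimethylsilyloxy)-5βH-hydroazula-6,8-diene | CC(C)[C@]1(O[Si](C)(C)C)CC[C@]2(C)CC=C(C)C=C(O[Si](C)(C)C)[C@@H]12 | intermediate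
23 | 4β-isopropyl-1α,8-dimethyl-4α,9β-bis(trimethylsilyloxy)-5βH-hydroazul-7-en-6-one | CC(C)[C@]1(O[Si](C)(C)C)CC[C@]2(C)C[C@H](O[Si](C)(C)C)C(C)=CC(=O)[C@@H]12 | intermediate
24 | 4α,9β-dihydroxy-4β-isopropyl-1α,8-dimethyl-5βH-hydroazul-7-en-6-one | CC(C)[C@]1(O)CC[C@]2(C)C[C@H](O)C(C)=CC(=O)[C@@H]12 | intermediate
25 | 9β-acetoxy-4α-hydroxy-4β-isopropyl-1α,8-dimethyl-5βH-hydroazul-7-en-6-one | CC(C)[C@]1(O)CC[C@]2(C)C[C@H](OC(C)=O)C(C)=CC(=O)[C@@H]12 | intermediate
26 | 9β-acetoxy-4β-isopropyl-1α,8-dimethyl-5βH-hydroazul-7-ene-4α,6β-diol | CC(C)[C@]1(O)CC[C@]2(C)C[C@H](OC(C)=O)C(C)=C[C@H](O)[C@@H]12 | intermediate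
27 | 4-(tert-butyldimethylsilyloxy)benzoic acid | CC(C)(C)[Si](C)(C)Oc1ccc(cc1)C(=O)O | starting material
28 | 9β-acetoxy-4α-hydroxy-4β-isopropyl-1α,8-dimethyl-5βH-hydroazul-7-en-6β-yl 4-(tert-butyldimethylsilyloxy)benzoate | CC(C)[C@]1(O)CC[C@]2(C)C[C@H](OC(C)=O)C(C)=C[C@H](OC(=O)c3ccc(O[Si](C)(C)C(C)(C)C)cc3)[C@@H]12 | intermediate
29 | (3R,3aS,4S,7S,8aR)-7-acetoxy-3-hydroxy-6,8a-dimethyl-3-(propan-2-yl)-1,2,3,3a,4,7,8,8a-octahydroazulen-4-yl 4-hydroxybenzoate | CC(C)[C@]1(O)CC[C@]2(C)C[C@H](OC(C)=O)C(C)=C[C@H](OC(=O)c3ccc(O)cc3)[C@@H]12 | target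

**Count and risks**

Total step count: 18. Longest linear sequence: 18 steps (1 to 29); acid 27 enters at step 17.

Steps most likely to fail:

Step 14. The soft enolisation may run toward the C8 methyl group (exocyclic dienol ether), or the peracid may attack C7 or the α face, giving regio- or stereoisomeric hydroxy enones. The fallback sets out from 21 and returns at 28, moving the C9 oxygenation behind the C6 chemistry. Methanolysis of the silyl ether (citric acid, MeOH) should give the 4α-hydroxy enone F1. Evans–Saksena reduction with Me4NBH(OAc)3 should give the 4α,6β-diol F2. Steglich esterification with 27 (DCC, DMAP) should give the C6 ester F3. Riley allylic oxidation (SeO2, tBuOOH, CH2Cl2) should then hydroxylate the ring methylene C9 at the more substituted end of the C7=C8 alkene, on the β face away from the axial C1 methyl, to give the 9β-alcohol F4. Acetylation (Ac2O, pyridine) converts F4 into 28.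

Step 9. The basic reagent may enolise the hindered cyclopentanone, with β-elimination of the C6 silyloxy group, or reduce it by β-hydride transfer, or add with low facial selectivity. The fallback sets out from 14 and returns at 15, using a smaller, less basic sp2 nucleophile followed by saturation. Isopropenylmagnesium bromide with CeCl3 (THF, −78 °C) should add from the β face to give the isopropenyl carbinol F5. Hydrogenation of its 1,1-disubstituted alkene (H2, Pd/C, EtOAc) gives 15.

Step 2. Acrolein may undergo 1,4-addition or oligomerisation, the aldolate may revert or dehydrate under the basic conditions, and facial control at C5 may be incomplete. The fallback sets out from 5 and returns at 10, replacing the metal enolate by a Lewis-acid-mediated open-transition-state addition. A Mukaiyama aldol of 5 with 6 (TiCl4, CH2Cl2, −78 °C) should give 8 or, if it is syn-selective, the C4-epimeric aldol F6. F6 would be reduced with Me4NBH(OAc)3 (anti-selective) to the 1,3-anti diol F7, which carries the same β-hydroxyl at C6 as 9. MnO2 oxidation of F7 gives 10.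

Further compounds
F1 | step 14 | 4α-hydroxy-4β-isopropyl-1α,8-dimethyl-5βH-hydroazul-7-en-6-one | CC(C)[C@]1(O)CC[C@]2(C)CCC(C)=CC(=O)[C@@H]12
F2 | step 14 | 4β-isopropyl-1α,8-dimethyl-5βH-hydroazul-7-ene-4α,6β-diol | CC(C)[C@]1(O)CC[C@]2(C)CCC(C)=C[C@H](O)[C@@H]12
F3 | step 14 | 4α-hydroxy-4β-isopropyl-1α,8-dimethyl-5βH-hydroazul-7-en-6β-yl 4-(tert-butyldimethylsilyloxy)benzoate | CC(C)[C@]1(O)CC[C@]2(C)CCC(C)=C[C@H](OC(=O)c3ccc(O[Si](C)(C)C(C)(C)C)cc3)[C@@H]12
F4 | step 14 | 4α,9β-dihydroxy-4β-isopropyl-1α,8-dimethyl-5βH-hydroazul-7-en-6β-yl 4-(tert-butyldimethylsilyloxy)benzoate | CC(C)[C@]1(O)CC[C@]2(C)C[C@H](O)C(C)=C[C@H](OC(=O)c3ccc(O[Si](C)(C)C(C)(C)C)cc3)[C@@H]12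
F5 | step 9 | 1α-methyl-4β-(prop-1-en-2-yl)-6β-(triisopropylsilyloxy)-5βH-perhydroazulen-4α-ol | C=C(C)[C@]1(O)CC[C@]2(C)CCCC[C@H](O[Si](C(C)C)(C(C)C)C(C)C)[C@@H]12
F6 | step 2 | 2-(1-hydroxyprop-2-en-1-yl)-3-methyl-3-[1-(trimethylsilyl)ethenyl]cycloheptan-1-one (syn aldol; C4 epimer of 8) | C=C([Si](C)(C)C)[C@]1(C)CCCCC(=O)[C@H]1[C@@H](O)C=C
F7 | step 2 | 2-(1-hydroxyprop-2-en-1-yl)-3-methyl-3-[1-(trimethylsilyl)ethenyl]cycloheptan-1-ol (1,3-anti diol; C4 epimer of 9) | C=C([Si](C)(C)C)[C@]1(C)CCCC[C@H](O)[C@H]1[C@@H](O)C=C
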